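If the larger initiator charge counted for nothing, the dawn run was my whole guide to the flask, so I took that null case as the zero of my scale.

| setting | dawn | flask |
|---|---|---|
| solid substrate | 0.20 M | 0.20 M |
| reagent | 1.5 equiv (fed, over 10 min) | 1.50 equiv (fed, over 10 min) |
| initiator | 0.44 mol% | 0.88 mol% |
| remark | run made earlier |  |
| time |  | 5.0 h |

dawn run (percent of the solid substrate charged)

| time / min | solid substrate / % | target / % |
|---|---|---|
| 5.00 | 96 | 0 |
| 15.0 | 96 | 0 |
| 30.0 | 88 | 7 |
| 40.0 | 85 | 5 |
| 60.0 | 81 | 8 |

(standard deviation of a reading: 1.5 percentage points)

- as a solid, counted per litre of solution: solid substrate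
- the numbers in the tables scatter with a standard deviation of 1.5 percentage points
- at the start none of the solid substrate is in solution
- what has only dissolved of solid substrate counts as not reacted
- starting material means what is dissolved; the solid is not counted in it
- no earlier run changes the charge of initiator; that part of a forecast is a guess

1. part of the solid substrate that has turned into other species by 5.0 h (what has only dissolved does not count)
2. amount of target at 5.0 h, in percent of the solid substrate charged
3. amount of starting material at 5.0 h, in percent of the solid substrate charged

I read the table row by row. At 5.00 min and 15.0 min the solid substrate stood at 96% and 96%, with 0% target, so I took this early loss as dissolving. From 15.0 min to 60.0 min the solid fell to 81%, through 88% and 85%. As a simplification, I treated that stretch as straight and zero-order in solid, and defined the take-up rate r, the concentration of solid leaving per minute, as 6.67 × 10⁻⁴ M min⁻¹, a reading from two noisy points.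

Adding the early loss to r carried on to 5.0 h, I reckoned 0.198 M of solid gone from the flask, leaving 1.00% of its charge. I committed to that figure and did not split the dissolved material between target and starting material.

The forecast gave 70% conversion, 39% target and 4% starting material, reasoning that “selectivity is about 0.55”. Its figures leave 26.0% as solid, more than my figure.

The flask gave 83.0% conversion, 83.0% target and 11.8% starting material, with 5.14% solid left.

    initiator → 2 initiating radical (k = 0.00149 min⁻¹)
    starting material + initiating radical → capped initiator + first chain carrier (k = 2.77 × 10⁵ L mol⁻¹ s⁻¹)
    reagent + first chain carrier ⇌ target + second chain carrier (K = 0.450, k = 6.34 × 10⁵ L mol⁻¹ s⁻¹)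
    starting material + second chain carrier → by-product + first chain carrier (k = 38000 L mol⁻¹ s⁻¹)
    2 second chain carrier → ended chains (k = 2.30 × 10⁸ L mol⁻¹ s⁻¹)
    solid substrate ⇌ starting material, rate k6*(cs6 - [starting material]) while solid is left; crystals form when [starting material] > cs6 (solubility = 0.140 M, k = 0.00526 min⁻¹)

The flask had lost 0.190 M of solid by 5.00 h, against my 0.198 M. I then put the same 6.67 × 10⁻⁴ M min⁻¹ on the neighbour flask charged with 0.80 M of solid substrate, its equivalents and loadings as in the recipe, keeping the early loss at the same concentration. That reckoning left 75.3% of its charge as solid. The neighbour flask held 74.6% solid at 5.00 h, with 23.8% target.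

Readings and results are calculated on assumed constants; scatter was added.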